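**Retrosynthetic overview**
1. Last bonds: the C19–O ester (acylation of the 19-ol with O-silylated p-coumaric acid) and the 2-substituted diene C13–C16 (terminal alkyne plus ethylene, enyne metathesis).
2. The quaternary C4 (C18, C19) comes from a C4 ketone: one-carbon homologation to the aldehyde, then methylation anti to the axial C10 methyl.
3. Ring B is closed by the C6–C7 bond in an intramolecular Hosomi–Sakurai conjugate addition on a monocyclic ring A enone. The enabling feature: C7–C8(=C17)–C9 is a 2-substituted allyl unit (the footprint of an allylsilane), and C6 is β to C4 through C5, so a temporary C4 ketone makes exocyclic C5=C6 the acceptor; C6=C5–C10–C9–C8=C7 is a 1,5-diene that closes tail to tail through a chair.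
4. C9–C10 and both stereocentres come from an Ireland–Claisen rearrangement of a hex-5-ynoate of a ring A allylic alcohol. The face is set by a temporary C4 silyloxy stereocentre (CBS reduction), which then becomes the activating ketone and finally the quaternary C4.
5. Ring order: ring A is bought (3-methylcyclohex-2-enone), ring B forms in the key step; C8, C9, C11–C14 come from hex-5-ynoic acid.

Key step: step 12

Remark: labdane numbering is used for atoms; the SMILES is read as (4R,5S,9R,10S), the ent-labdane series, with the C10 methyl, the C19 oxymethylene and the C9 side chain on one face of the trans-decalin and H5 and H9 on the other.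

**Step 1**
Reactants: 1 3-methylcyclohex-2-en-1-one
Product: 2 2-iodo-3-methylcyclohex-2-en-1-one
Conditions: I2 (2 equiv), pyridine–CH2Cl2, 0 °C → rt
Reagents that add atoms: iodine, II
Why: Johnson-type α-iodination (pyridine conjugate addition, iodination of the enolate, elimination) places iodine only on the α-carbon, the future C5; no stereocentre is formed.

**Step 2**
Reactants: 2 2-iodo-3-methylcyclohex-2-en-1-one
Product: 3 (1R)-2-iodo-3-methylcyclohex-2-en-1-ol
Conditions: (S)-1-methyl-3,3-diphenyltetrahydro-1H,3H-pyrrolo[1,2-c][1,3,2]oxazaborole ((S)-Me-CBS, 0.2 equiv), BH3·SMe2, THF, −20 °C; MeOH quench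
Reagents that add atoms: none
Why: Corey–Bakshi–Shibata reduction in which the iodine-bearing alkene carbon acts as the large ketone substituent, so hydride delivery should give the (R)-alcohol, the temporary C4 stereocentre, with high enantioselectivity.

**Step 3**
Reactants: 3 (1R)-2-iodo-3-methylcyclohex-2-en-1-ol
Product: 4 triethyl{[(1R)-2-iodo-3-methylcyclohex-2-en-1-yl]oxy}silane
Conditions: Et3SiCl, imidazole, DMF, 0 °C
Reagents that add atoms: chlorotriethylsilane, CC[Si](Cl)(CC)CC
Why: standard silylation of a secondary allylic alcohol; the triethylsilyl ether is chosen because mild acid removes it later without harming an allylsilane or an alkynylsilane.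

**Step 4**
Reactants: 4 triethyl{[(1R)-2-iodo-3-methylcyclohex-2-en-1-yl]oxy}silane
Product: 5 [(6R)-2-methyl-6-(triethylsilyloxy)cyclohex-1-en-1-yl]methanol
Conditions: tBuLi (2.1 equiv), Et2O, −78 °C; (CH2O)n, −78 → 0 °C
Reagents that add atoms: formaldehyde (from paraformaldehyde), C=O
Why: iodine–lithium exchange and addition of the vinyllithium to formaldehyde install C6 as a primary allylic alcohol without touching the silyloxy stereocentre.

**Step 5**
Reactants: 6 hex-5-ynoic acid
Product: 7 6-(triisopropylsilyl)hex-5-ynoic acid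
Conditions: nBuLi (2.1 equiv), THF, −78 → 0 °C; iPr3SiCl, → rt; 1 M HCl work-up
Reagents that add atoms: chlorotriisopropylsilane, CC(C)[Si](Cl)(C(C)C)C(C)C
Why: the carboxylate–acetylide dianion is C-silylated at the acetylide (alkyne protection), masking the acidic alkyne C–H for the base-mediated steps ahead.

**Step 6**
Reactants: 5 [(6R)-2-methyl-6-(triethylsilyloxy)cyclohex-1-en-1-yl]methanol; 7 6-(triisopropylsilyl)hex-5-ynoic acid
Product: 8 [(6R)-2-methyl-6-(triethylsilyloxy)cyclohex-1-en-1-yl]methyl 6-(triisopropylsilyl)hex-5-ynoate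
Conditions: N-(3-dimethylaminopropyl)-N'-ethylcarbodiimide hydrochloride (EDC·HCl), 4-(dimethylamino)pyridine, CH2Cl2, rt
Reagents that add atoms: none
Why: Steglich-type carbodiimide esterification of an unhindered primary allylic alcohol; no stereocentre is affected.

**Step 7**
Reactants: 8 [(6R)-2-methyl-6-(triethylsilyloxy)cyclohex-1-en-1-yl]methyl 6-(triisopropylsilyl)hex-5-ynoate
Product: 11 (2S)-2-[(1S,3R)-1-methyl-2-methylidene-3-(triethylsilyloxy)cyclohexyl]-6-(triisopropylsilyl)hex-5-ynoic acid, via (Z)-silyl ketene acetal 9 (not isolated), via trimethylsilyl ester 10 (not isolated)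
Conditions: LiN(iPr)2 (1.2 equiv), THF–HMPA 4:1, −78 °C; Me3SiCl, −78 °C → rt, then 60 °C; dilute aqueous citric acid work-up
Reagents that add atoms: none
Why: Ireland–Claisen rearrangement: enolisation in THF–HMPA should give the Z(O)-enolate and hence ketene acetal 9 with the chain cis to OSiMe3, whose chair transition state puts that chain equatorial and the ring methyl axial (C9 relative to C10), while bond formation at C10 anti to the pseudoaxial C4–OSiEt3 group (no 1,3-diaxial-type contact) should set C10 relative to C4 and move the ring alkene to the exocyclic C5=C6 position.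

**Step 8**
Reactants: 11 (2S)-2-[(1S,3R)-1-methyl-2-methylidene-3-(triethylsilyloxy)cyclohexyl]-6-(triisopropylsilyl)hex-5-ynoic acid
Product: 12 methyl (2S)-2-[(1S,3R)-1-methyl-2-methylidene-3-(triethylsilyloxy)cyclohexyl]-6-(triisopropylsilyl)hex-5-ynoate
Conditions: Me3SiCHN2, MeOH–toluene, 0 °C → rt
Reagents that add atoms: (trimethylsilyl)diazomethane, C[Si](C)(C)C=[N+]=[N-]
Why: O-methylation of the acid by the diazomethane surrogate needs no base, so the α-stereocentre (C9) and both silyl groups should be untouched.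

**Step 9**
Reactants: 12 methyl (2S)-2-[(1S,3R)-1-methyl-2-methylidene-3-(triethylsilyloxy)cyclohexyl]-6-(triisopropylsilyl)hex-5-ynoate
Product: 14 triethyl{[(1R,3S)-3-methyl-2-methylidene-3-[(3S)-2-[(trimethylsilyl)methyl]-7-(triisopropylsilyl)hept-1-en-6-yn-3-yl]cyclohexyl]oxy}silane, via bis(silylmethyl)carbinol 13 (not isolated)
Conditions: Me3SiCH2MgCl (5 equiv), CeCl3 (5 equiv), THF, −78 °C → rt; then silica gel, CH2Cl2, rt
Reagents that add atoms: (trimethylsilyl)methylmagnesium chloride, C[Si](C)(C)C[Mg]Cl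
Why: Bunnelle–Narayanan allylsilane synthesis: the organocerium reagent adds twice to the ester without enolising C9, and Peterson elimination of one β-silyl group from the tertiary carbinol gives the 2-substituted allylsilane (C7, C8, C17).

**Step 10**
Reactants: 14 triethyl{[(1R,3S)-3-methyl-2-methylidene-3-[(3S)-2-[(trimethylsilyl)methyl]-7-(triisopropylsilyl)hept-1-en-6-yn-3-yl]cyclohexyl]oxy}silane
Product: 15 (1R,3S)-3-methyl-2-methylidene-3-[(3S)-2-[(trimethylsilyl)methyl]-7-(triisopropylsilyl)hept-1-en-6-yn-3-yl]cyclohexan-1-ol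
Conditions: pyridinium p-toluenesulfonate (cat.), MeOH, 0 °C → rt
Reagents that add atoms: none
Why: mild acid-catalysed methanolysis cleaves the secondary triethylsilyl ether, while the allyl- and alkynylsilanes, which need strong acid or fluoride, should survive.

**Step 11**
Reactants: 15 (1R,3S)-3-methyl-2-methylidene-3-[(3S)-2-[(trimethylsilyl)methyl]-7-(triisopropylsilyl)hept-1-en-6-yn-3-yl]cyclohexan-1-ol
Product: 16 (3S)-3-methyl-2-methylidene-3-[(3S)-2-[(trimethylsilyl)methyl]-7-(triisopropylsilyl)hept-1-en-6-yn-3-yl]cyclohexan-1-one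
Conditions: Dess–Martin periodinane, NaHCO3, CH2Cl2, 0 °C → rt; used at once
Reagents that add atoms: none
Why: buffered Dess–Martin oxidation of the allylic alcohol gives the α-methylene ketone and erases the temporary C4 stereocentre once it has done its work.

**Step 12**
Reactants: 16 (3S)-3-methyl-2-methylidene-3-[(3S)-2-[(trimethylsilyl)methyl]-7-(triisopropylsilyl)hept-1-en-6-yn-3-yl]cyclohexan-1-one
Product: 18 (4aS,5R,8aS)-4a-methyl-6-methylidene-5-[4-(triisopropylsilyl)but-3-yn-1-yl]octahydronaphthalen-1(2H)-one, via ethylaluminium enolate 17 (not isolated)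
Conditions: EtAlCl2 (1.5 equiv), toluene, −78 → −30 °C; aqueous NaHCO3 work-up; DBU (cat.), CH2Cl2, rt if C5 needs equilibration
Reagents that add atoms: none
Why: EtAlCl2 binds the C4 carbonyl of the s-cis α-methylene ketone, the allylsilane terminus C7 adds to the exocyclic β-carbon C6, and the β-silyl cation at C8 loses the silyl group, giving the C8=C17 exocyclic methylene regiospecifically and a C4–C5 aluminium enolate. This is an intramolecular Hosomi–Sakurai conjugate addition, closest to the known Lewis-acid cyclisations of enones carrying a tethered 2-(silylmethyl)allyl group to methylenecyclohexanes. Ring B closes 6-endo-trig at both π systems through a chair-like array C6=C5–C10–C9–C8=C7 with the C9 chain equatorial and the C10 methyl axial. The one new stereocentre, C5, is set when the enolate is protonated anti to the axial C10 methyl, giving the trans-decalone, which is also expected to be the more stable epimer, so base equilibration can correct a kinetic mixture. The step needs conjugate attack at C6 instead of 1,2-attack at C4 and ring closure before protodesilylation; the unhindered terminal β-CH2, the allylsilane–Lewis acid pairing and the preference of C9 for the equatorial position on ring A (1,2-attack needs it axial) should secure this.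

**Step 13**
Reactants: 18 (4aS,5R,8aS)-4a-methyl-6-methylidene-5-[4-(triisopropylsilyl)but-3-yn-1-yl]octahydronaphthalen-1(2H)-one
Product: 20 (4aR,5R,8aR)-4a-methyl-6-methylidene-5-[4-(triisopropylsilyl)but-3-yn-1-yl]decahydronaphthalene-1-carbaldehyde (both C1 epimers), via methyl enol ether 19 (not isolated)
Conditions: Ph3P(CH2OMe)Cl (3 equiv), KN(SiMe3)2 (2.8 equiv), THF, 0 °C → rt; then 2 M HCl, THF, rt
Reagents that add atoms: (methoxymethyl)triphenylphosphonium chloride, [Cl-].COC[P+](c1ccccc1)(c1ccccc1)c1ccccc1; water, O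
Why: Wittig methoxymethylenation and enol ether hydrolysis are the standard one-carbon homologation of a ketone to the aldehyde (C19); the two C4 epimers converge in the next step.

**Step 14**
Reactants: 20 (4aR,5R,8aR)-4a-methyl-6-methylidene-5-[4-(triisopropylsilyl)but-3-yn-1-yl]decahydronaphthalene-1-carbaldehyde
Product: 21 (1R,4aS,5R,8aS)-1,4a-dimethyl-6-methylidene-5-[4-(triisopropylsilyl)but-3-yn-1-yl]decahydronaphthalene-1-carbaldehyde
Conditions: KOtBu (1.5 equiv), MeI (5 equiv), THF, 0 °C
Reagents that add atoms: iodomethane, CI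
Why: enolate C-methylation of the α-branched aldehyde, in which iodomethane should approach the exocyclic enolate equatorially, anti to the 1,3-related axial C10 methyl, placing C18 trans and the formyl carbon C19 cis to the C10 methyl as in the target.

**Step 15**
Reactants: 21 (1R,4aS,5R,8aS)-1,4a-dimethyl-6-methylidene-5-[4-(triisopropylsilyl)but-3-yn-1-yl]decahydronaphthalene-1-carbaldehyde
Product: 22 [(1R,4aS,5R,8aS)-1,4a-dimethyl-6-methylidene-5-[4-(triisopropylsilyl)but-3-yn-1-yl]decahydronaphthalen-1-yl]methanol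
Conditions: NaBH4, MeOH, 0 °C
Reagents that add atoms: none
Why: borohydride reduction of the neopentyl aldehyde to the primary alcohol; no stereocentre is affected.

**Step 16**
Reactants: 22 [(1R,4aS,5R,8aS)-1,4a-dimethyl-6-methylidene-5-[4-(triisopropylsilyl)but-3-yn-1-yl]decahydronaphthalen-1-yl]methanol
Product: 23 [(1R,4aS,5R,8aS)-5-(but-3-yn-1-yl)-1,4a-dimethyl-6-methylidenedecahydronaphthalen-1-yl]methanol
Conditions: Bu4NF (1 M in THF), THF, rt
Reagents that add atoms: none
Why: fluoride cleaves the alkynyl C–Si bond (alkyne deprotection) to free the terminal alkyne; no other silyl group is left in the molecule.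

**Step 17**
Reactants: 23 [(1R,4aS,5R,8aS)-5-(but-3-yn-1-yl)-1,4a-dimethyl-6-methylidenedecahydronaphthalen-1-yl]methanol
Product: 24 [(1R,4aS,5R,8aS)-1,4a-dimethyl-6-methylidene-5-(3-methylidenepent-4-en-1-yl)decahydronaphthalen-1-yl]methanol
Conditions: ethylene (1 atm), second-generation Grubbs catalyst RuCl2(=CHPh)(PCy3)(H2IMes) (10 mol%), toluene, 80 °C
Reagents that add atoms: ethylene, C=C
Why: cross enyne metathesis with ethylene (the ruthenium alkylidene adds to the alkyne and the vinylcarbene turns over with ethylene) converts the terminal alkyne into the 2-substituted buta-1,3-diene C13(=C16)–C14=C15, while the hindered 1,1-disubstituted C8=C17 alkene should not react.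

**Step 18**
Reactants: 25 (E)-3-(4-hydroxyphenyl)prop-2-enoic acid (p-coumaric acid)
Product: 27 (E)-3-[4-(tert-butyldimethylsilyloxy)phenyl]prop-2-enoic acid, via bis-silylated coumarate 26 (not isolated)
Conditions: tBuMe2SiCl (2.5 equiv), imidazole, DMF, rt; then AcOH–THF–H2O, rt
Reagents that add atoms: tert-butyl(chloro)dimethylsilane, CC(C)(C)[Si](C)(C)Cl
Why: exhaustive silylation followed by selective hydrolysis of the labile silyl ester leaves the phenol protected and the acid free.

**Step 19**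
Reactants: 24 [(1R,4aS,5R,8aS)-1,4a-dimethyl-6-methylidene-5-(3-methylidenepent-4-en-1-yl)decahydronaphthalen-1-yl]methanol; 27 (E)-3-[4-(tert-butyldimethylsilyloxy)phenyl]prop-2-enoic acid
Product: 28 [(1R,4aS,5R,8aS)-1,4a-dimethyl-6-methylidene-5-(3-methylidenepent-4-en-1-yl)decahydronaphthalen-1-yl]methyl (E)-3-[4-(tert-butyldimethylsilyloxy)phenyl]prop-2-enoate
Conditions: EDC·HCl, 4-(dimethylamino)pyridine, CH2Cl2, rt → 40 °C
Reagents that add atoms: none
Why: Steglich-type acylation of the neopentyl primary alcohol; the E geometry of the cinnamate should be preserved.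

**Step 20**
Reactants: 28 [(1R,4aS,5R,8aS)-1,4a-dimethyl-6-methylidene-5-(3-methylidenepent-4-en-1-yl)decahydronaphthalen-1-yl]methyl (E)-3-[4-(tert-butyldimethylsilyloxy)phenyl]prop-2-enoate
Product: 29 [(1R,4aS,5R,8aS)-1,4a-dimethyl-6-methylidene-5-(3-methylidenepent-4-en-1-yl)decahydronaphthalen-1-yl]methyl (E)-3-(4-hydroxyphenyl)prop-2-enoate (CNP0131099.1)
Conditions: Bu4NF, AcOH, THF, 0 °C
Reagents that add atoms: none
Why: buffered fluoride desilylation of the aryl silyl ether is much faster than any attack on the ester or the dienes and should release the target.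

**Compound list**
1 | 3-methylcyclohex-2-en-1-one | CC1=CC(=O)CCC1 | starting material
2 | 2-iodo-3-methylcyclohex-2-en-1-one | CC1=C(I)C(=O)CCC1 | intermediate
3 | (1R)-2-iodo-3-methylcyclohex-2-en-1-ol | CC1=C(I)[C@H](O)CCC1 | intermediate
4 | triethyl{[(1R)-2-iodo-3-methylcyclohex-2-en-1-yl]oxy}silane | CC1=C(I)[C@H](O[Si](CC)(CC)CC)CCC1 | intermediate
5 | [(6R)-2-methyl-6-(triethylsilyloxy)cyclohex-1-en-1-yl]methanol | CC1=C(CO)[C@H](O[Si](CC)(CC)CC)CCC1 | intermediate
6 | hex-5-ynoic acid | C#CCCCC(=O)O | starting material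
7 | 6-(triisopropylsilyl)hex-5-ynoic acid | CC(C)[Si](C(C)C)(C(C)C)C#CCCCC(=O)O | intermediate
8 | [(6R)-2-methyl-6-(triethylsilyloxy)cyclohex-1-en-1-yl]methyl 6-(triisopropylsilyl)hex-5-ynoate | CC(C)[Si](C(C)C)(C(C)C)C#CCCCC(=O)OCC1=C(C)CCC[C@H]1O[Si](CC)(CC)CC | intermediate
9 | (Z)-O-trimethylsilyl ketene acetal of 8 | CC(C)[Si](C(C)C)(C(C)C)C#CCC/C=C(\O[Si](C)(C)C)OCC1=C(C)CCC[C@H]1O[Si](CC)(CC)CC | intermediate
10 | trimethylsilyl ester of acid 11 | CC(C)[Si](C(C)C)(C(C)C)C#CCC[C@H](C(=O)O[Si](C)(C)C)[C@]1(C)CCC[C@@H](O[Si](CC)(CC)CC)C1=C | intermediate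
11 | (2S)-2-[(1S,3R)-1-methyl-2-methylidene-3-(triethylsilyloxy)cyclohexyl]-6-(triisopropylsilyl)hex-5-ynoic acid | CC(C)[Si](C(C)C)(C(C)C)C#CCC[C@H](C(=O)O)[C@]1(C)CCC[C@@H](O[Si](CC)(CC)CC)C1=C | intermediate
12 | methyl (2S)-2-[(1S,3R)-1-methyl-2-methylidene-3-(triethylsilyloxy)cyclohexyl]-6-(triisopropylsilyl)hex-5-ynoate | CC(C)[Si](C(C)C)(C(C)C)C#CCC[C@H](C(=O)OC)[C@]1(C)CCC[C@@H](O[Si](CC)(CC)CC)C1=C | intermediate
13 | tertiary carbinol from double addition to 12, bearing two (trimethylsilyl)methyl groups on C8 | CC(C)[Si](C(C)C)(C(C)C)C#CCC[C@H](C(O)(C[Si](C)(C)C)C[Si](C)(C)C)[C@]1(C)CCC[C@@H](O[Si](CC)(CC)CC)C1=C | intermediate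
14 | triethyl{[(1R,3S)-3-methyl-2-methylidene-3-[(3S)-2-[(trimethylsilyl)methyl]-7-(triisopropylsilyl)hept-1-en-6-yn-3-yl]cyclohexyl]oxy}silane | CC(C)[Si](C(C)C)(C(C)C)C#CCC[C@H](C(=C)C[Si](C)(C)C)[C@]1(C)CCC[C@@H](O[Si](CC)(CC)CC)C1=C | intermediate
15 | (1R,3S)-3-methyl-2-methylidene-3-[(3S)-2-[(trimethylsilyl)methyl]-7-(triisopropylsilyl)hept-1-en-6-yn-3-yl]cyclohexan-1-ol | CC(C)[Si](C(C)C)(C(C)C)C#CCC[C@H](C(=C)C[Si](C)(C)C)[C@]1(C)CCC[C@@H](O)C1=C | intermediate
16 | (3S)-3-methyl-2-methylidene-3-[(3S)-2-[(trimethylsilyl)methyl]-7-(triisopropylsilyl)hept-1-en-6-yn-3-yl]cyclohexan-1-one | CC(C)[Si](C(C)C)(C(C)C)C#CCC[C@H](C(=C)C[Si](C)(C)C)[C@]1(C)CCCC(=O)C1=C | intermediate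
17 | chloro(ethyl)aluminium C4–C5 enolate of 18 | CC(C)[Si](C(C)C)(C(C)C)C#CCC[C@@H]1C(=C)CCC2=C(O[Al](Cl)CC)CCC[C@@]12C | intermediate
18 | (4aS,5R,8aS)-4a-methyl-6-methylidene-5-[4-(triisopropylsilyl)but-3-yn-1-yl]octahydronaphthalen-1(2H)-one | CC(C)[Si](C(C)C)(C(C)C)C#CCC[C@@H]1C(=C)CC[C@@H]2C(=O)CCC[C@@]12C | intermediate
19 | 1-(methoxymethylidene) enol ether of 18 (E/Z mixture) | CC(C)[Si](C(C)C)(C(C)C)C#CCC[C@@H]1C(=C)CC[C@@H]2C(=COC)CCC[C@@]12C | intermediate
20 | (4aR,5R,8aR)-4a-methyl-6-methylidene-5-[4-(triisopropylsilyl)but-3-yn-1-yl]decahydronaphthalene-1-carbaldehyde (C1 epimers) | CC(C)[Si](C(C)C)(C(C)C)C#CCC[C@@H]1C(=C)CC[C@@H]2C(C=O)CCC[C@@]12C | intermediate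
21 | (1R,4aS,5R,8aS)-1,4a-dimethyl-6-methylidene-5-[4-(triisopropylsilyl)but-3-yn-1-yl]decahydronaphthalene-1-carbaldehyde | CC(C)[Si](C(C)C)(C(C)C)C#CCC[C@@H]1C(=C)CC[C@@H]2[C@](C)(C=O)CCC[C@@]12C | intermediate
22 | [(1R,4aS,5R,8aS)-1,4a-dimethyl-6-methylidene-5-[4-(triisopropylsilyl)but-3-yn-1-yl]decahydronaphthalen-1-yl]methanol | CC(C)[Si](C(C)C)(C(C)C)C#CCC[C@@H]1C(=C)CC[C@@H]2[C@](C)(CO)CCC[C@@]12C | intermediate
23 | [(1R,4aS,5R,8aS)-5-(but-3-yn-1-yl)-1,4a-dimethyl-6-methylidenedecahydronaphthalen-1-yl]methanol | C#CCC[C@@H]1C(=C)CC[C@@H]2[C@](C)(CO)CCC[C@@]12C | intermediate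
24 | [(1R,4aS,5R,8aS)-1,4a-dimethyl-6-methylidene-5-(3-methylidenepent-4-en-1-yl)decahydronaphthalen-1-yl]methanol | C=CC(=C)CC[C@@H]1C(=C)CC[C@@H]2[C@](C)(CO)CCC[C@@]12C | intermediate
25 | (E)-3-(4-hydroxyphenyl)prop-2-enoic acid | OC(=O)/C=C/c1ccc(O)cc1 | starting material
26 | tert-butyldimethylsilyl (E)-3-[4-(tert-butyldimethylsilyloxy)phenyl]prop-2-enoate | CC(C)(C)[Si](C)(C)OC(=O)/C=C/c1ccc(O[Si](C)(C)C(C)(C)C)cc1 | intermediate
27 | (E)-3-[4-(tert-butyldimethylsilyloxy)phenyl]prop-2-enoic acid | OC(=O)/C=C/c1ccc(O[Si](C)(C)C(C)(C)C)cc1 | intermediate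
28 | O-silylated coumarate ester of 24 | C=CC(=C)CC[C@@H]1C(=C)CC[C@@H]2[C@](C)(COC(=O)/C=C/c3ccc(O[Si](C)(C)C(C)(C)C)cc3)CCC[C@@]12C | intermediate
29 | [(1R,4aS,5R,8aS)-1,4a-dimethyl-6-methylidene-5-(3-methylidenepent-4-en-1-yl)decahydronaphthalen-1-yl]methyl (E)-3-(4-hydroxyphenyl)prop-2-enoate | C=CC(=C)CC[C@@H]1C(=C)CC[C@@H]2[C@](C)(COC(=O)/C=C/c3ccc(O)cc3)CCC[C@@]12C | target

**Step count and risks**
Total step count: 20. Longest linear sequence: 18 (steps 1–4, 6–17, 19, 20).

Most likely to fail: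

1. Step 12 (key ring closure). The allylsilane may be protodesilylated, or C7 may attack the C4 carbonyl (1,2-mode, bridged carbinol), before conjugate closure; the enolate protonation may also give a cis/trans mixture at C5. Fallback, a silicon-free ene closure that sets out from acid 11 and returns at decalone 18: MeLi (2.5 equiv, Et2O, 0 °C) should convert 11 into the methyl ketone F1. Wittig methylenation (Ph3P=CH2, THF, reflux) should give the isopropenyl compound F2. Pyridinium p-toluenesulfonate in MeOH should free the allylic alcohol F3, and Dess–Martin oxidation should give the isopropenyl enone F4. Me2AlCl (CH2Cl2, −78 → 0 °C) should then promote a type 2 intramolecular ene reaction, in which the isopropenyl CH2 bonds to C6 and a methyl hydrogen moves to C5, giving 18 after base equilibration of C5.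

2. Step 7 (Ireland–Claisen). Leakage of ketene acetal geometry or a boat pathway would erode C9 relative to C10, and the rearrangement onto the tetrasubstituted alkene may be sluggish. Fallback, C10 first by a geometry-independent Claisen and C9 afterwards on a temporary lactone ring, setting out from allylic alcohol 5 and returning at acid 11: Johnson–Claisen rearrangement with triethyl orthoacetate (cat. EtCO2H, 140 °C) should give the ethyl ester F5 with C10 set as before. LiOH (THF–H2O) should give the acid F6. Iodolactonisation (I2, NaHCO3, MeCN) onto C5=C6 should give the cis-fused iodo-γ-lactone F7. Its lithium enolate (LiN(iPr)2, THF, −78 °C) should be alkylated on the convex face, cis to the C10 methyl, by 4-(triisopropylsilyl)but-3-yn-1-yl trifluoromethanesulfonate F9 (from the alcohol and Tf2O, 2,6-lutidine), giving the lactone F8. Zinc (EtOH, NH4Cl, reflux) should then open the lactone by reductive elimination, restoring the C5=C6 methylene and giving 11.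

3. Step 9 (allylsilane from a hindered ester). The second organocerium addition may stall at the ketone stage next to the crowded C9–C10 unit. Fallback, single addition then olefination, setting out from methyl ester 12 and returning at allylsilane 14: Me3SiCH2Li (1.2 equiv, pentane–THF, −78 → 0 °C) should add once to give the α-silyl ketone F10, and Wittig methylenation (Ph3P=CH2, THF, 0 °C → rt) should give 14.

**Further compounds**
F1 | step 12 | methyl ketone from 11: (3S)-3-[(1S,3R)-1-methyl-2-methylidene-3-(triethylsilyloxy)cyclohexyl]-7-(triisopropylsilyl)hept-6-yn-2-one | CC(C)[Si](C(C)C)(C(C)C)C#CCC[C@H](C(C)=O)[C@]1(C)CCC[C@@H](O[Si](CC)(CC)CC)C1=C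
F2 | step 12 | isopropenyl compound: triethylsilyl ether of F3 | CC(C)[Si](C(C)C)(C(C)C)C#CCC[C@H](C(C)=C)[C@]1(C)CCC[C@@H](O[Si](CC)(CC)CC)C1=C
F3 | step 12 | (1R,3S)-3-methyl-2-methylidene-3-[(3R)-2-methyl-7-(triisopropylsilyl)hept-1-en-6-yn-3-yl]cyclohexan-1-ol | CC(C)[Si](C(C)C)(C(C)C)C#CCC[C@H](C(C)=C)[C@]1(C)CCC[C@@H](O)C1=C
F4 | step 12 | (3S)-3-methyl-2-methylidene-3-[(3R)-2-methyl-7-(triisopropylsilyl)hept-1-en-6-yn-3-yl]cyclohexan-1-one | CC(C)[Si](C(C)C)(C(C)C)C#CCC[C@H](C(C)=C)[C@]1(C)CCCC(=O)C1=C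
F5 | step 7 | ethyl 2-[(1S,3R)-1-methyl-2-methylidene-3-(triethylsilyloxy)cyclohexyl]acetate | CCOC(=O)C[C@]1(C)CCC[C@@H](O[Si](CC)(CC)CC)C1=C
F6 | step 7 | 2-[(1S,3R)-1-methyl-2-methylidene-3-(triethylsilyloxy)cyclohexyl]acetic acid | OC(=O)C[C@]1(C)CCC[C@@H](O[Si](CC)(CC)CC)C1=C
F7 | step 7 | cis-fused iodo-γ-lactone (lactone oxygen and iodomethyl on C5, methyl on C10, triethylsilyloxy on C4) | O=C1C[C@]2(C)CCC[C@@H](O[Si](CC)(CC)CC)[C@]2(CI)O1
F8 | step 7 | C9-alkylated iodo-γ-lactone (butynyl chain cis to the C10 methyl) | O=C1[C@@H](CCC#C[Si](C(C)C)(C(C)C)C(C)C)[C@]2(C)CCC[C@@H](O[Si](CC)(CC)CC)[C@]2(CI)O1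
F9 | step 7 | 4-(triisopropylsilyl)but-3-yn-1-yl trifluoromethanesulfonate | CC(C)[Si](C(C)C)(C(C)C)C#CCCOS(=O)(=O)C(F)(F)F
F10 | step 9 | α-silyl ketone: (3S)-3-[(1S,3R)-1-methyl-2-methylidene-3-(triethylsilyloxy)cyclohexyl]-1-(trimethylsilyl)-7-(triisopropylsilyl)hept-6-yn-2-one | CC(C)[Si](C(C)C)(C(C)C)C#CCC[C@H](C(=O)C[Si](C)(C)C)[C@]1(C)CCC[C@@H](O[Si](CC)(CC)CC)C1=C
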